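## Retrosynthetic overview

1. C7–C8 bond (key step): an acyl anion equivalent made from 3,4,5-trimethoxybenzaldehyde by a chiral N-heterocyclic carbene adds Markovnikov across the O–CH=CH2 unit of an aryl vinyl ether. This one step forms the ketone, the methyl-bearing C8 and its (S) configuration.
2. Aryl–alkenyl bond: Suzuki coupling of a bromo aryl vinyl ether with the commercial (E)-3-methoxypropenyl pinacol boronate installs the complete side chain.
3. O–vinyl bond: transfer vinylation of 4-bromo-2-methoxyphenol with vinyl acetate.
4. No ring is formed; both benzene rings are bought. Bond order is O–vinyl, aryl–alkenyl, then C7–C8 last, so the base-sensitive stereocentre sees no later step.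

Assumption: the sense of induction of the new key step is not known in advance; the triazolium salt, equally available in both hands, is used as the enantiomer giving the (S) ketone (Re-face attack at the O-bearing vinyl carbon), and the sense is to be established on the first run (chiral HPLC, optical rotation).

## Route

Step 1
Reactants: 1 4-bromo-2-methoxyphenol; 2 vinyl acetate
Product: 3 4-bromo-2-methoxy-1-(vinyloxy)benzene
Conditions: 2 (2 equiv), [Ir(cod)Cl]2 (1 mol %), Na2CO3 (0.6 equiv), toluene, 100 °C
Reagents that add atoms: 2 vinyl acetate, CC(=O)OC=C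
Why: Iridium-catalysed transfer vinylation of a phenol (O–H addition across the vinyl ester, then β-acetate elimination) is established for electron-rich phenols, the carbonate removes the acetic acid, and the aryl bromide is inert to the monovalent iridium catalyst.

Step 2
Reactants: 3 4-bromo-2-methoxy-1-(vinyloxy)benzene; 4 (E)-2-(3-methoxyprop-1-en-1-yl)-4,4,5,5-tetramethyl-1,3,2-dioxaborolane
Product: 5 (E)-2-methoxy-4-(3-methoxyprop-1-en-1-yl)-1-(vinyloxy)benzene
Conditions: 4 (1.2 equiv), Pd(dppf)Cl2 (3 mol %), K2CO3 (2 equiv), 1,4-dioxane/H2O 5:1, 80 °C; chromatography on Et3N-washed silica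
Reagents that add atoms: 4 (E)-2-(3-methoxyprop-1-en-1-yl)-4,4,5,5-tetramethyl-1,3,2-dioxaborolane, COC/C=C/B1OC(C)(C)C(C)(C)O1
Why: Suzuki–Miyaura coupling of an alkenyl boronate transfers the propenyl group with retention of the E geometry, the vinyl ether is stable to aqueous base, and transmetalation is faster than Heck insertion of the vinyl ether.

Step 3
Reactants: 5 (E)-2-methoxy-4-(3-methoxyprop-1-en-1-yl)-1-(vinyloxy)benzene; 6 3,4,5-trimethoxybenzaldehyde
Product: 8 (S)-2-[2-methoxy-4-[(E)-3-methoxyprop-1-en-1-yl]phenoxy]-1-(3,4,5-trimethoxyphenyl)propan-1-one, via Breslow enaminol 7 (not isolated)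
Conditions: 6 (2 equiv), cis-2-mesityl-5a,10b-dihydro-4H,6H-indeno[2,1-b][1,2,4]triazolo[4,3-d][1,4]oxazin-2-ium chloride (20 mol %) of the enantiomeric series that gives (S)-8, K3PO4 (15 mol %), dry 1,4-dioxane (1 M), 70 °C, argon; direct filtration through silica, no basic work-up
Reagents that add atoms: 6 3,4,5-trimethoxybenzaldehyde, COc1cc(C=O)cc(OC)c1OC
Why: Proposed new method: an enantioselective intermolecular carbene-catalysed Markovnikov hydroacylation of an aryl vinyl ether, in which the carbene turns 6 into the nucleophilic Breslow enaminol 7 (acyl anion equivalent), whose O–H proton goes to the electron-rich terminal CH2 while its carbon bonds to the developing oxocarbenium carbon in a concerted, asynchronous five-membered (Conia-ene-like) transition state, the indane wall of the catalyst leaving the Re face of the O-bearing carbon open so that C8 is set as S, after which the carbene is released and every atom of 5 and 6 ends up in 8; the closest known reaction types are the carbene-catalysed intramolecular addition of acyl anion equivalents to enol ethers (benzofuranone synthesis) and the asymmetric carbene-catalysed hydroacylation of unactivated alkenes, styrenes and cyclopropenes, the hindered and less polarised cinnamyl alkene is expected to stay untouched, benzoin formation from excess 6 is reversible, and the base is kept below the azolium loading so that no free base remains to epimerise C8.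

## Compound list

1 | 4-bromo-2-methoxyphenol | COc1cc(Br)ccc1O | starting material
2 | vinyl acetate | CC(=O)OC=C | starting material
3 | 4-bromo-2-methoxy-1-(vinyloxy)benzene | C=COc1ccc(Br)cc1OC | intermediate
4 | (E)-2-(3-methoxyprop-1-en-1-yl)-4,4,5,5-tetramethyl-1,3,2-dioxaborolane | COC/C=C/B1OC(C)(C)C(C)(C)O1 | starting material
5 | (E)-2-methoxy-4-(3-methoxyprop-1-en-1-yl)-1-(vinyloxy)benzene | COC/C=C/c1ccc(OC=C)c(OC)c1 | intermediate
6 | 3,4,5-trimethoxybenzaldehyde | COc1cc(C=O)cc(OC)c1OC | starting material
7 | Breslow enaminol: cis-1-[hydroxy(3,4,5-trimethoxyphenyl)methylidene]-2-mesityl-1,2,5a,10b-tetrahydro-4H,6H-indeno[2,1-b][1,2,4]triazolo[4,3-d][1,4]oxazine, enol C=C geometry not defined, catalyst unit (one enantiomer) drawn without its configuration | COc1cc(cc(OC)c1OC)C(O)=C1N(c2c(C)cc(C)cc2C)N=C2COC3Cc4ccccc4C3N12 | intermediate (not isolated)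
8 | (S)-2-[2-methoxy-4-[(E)-3-methoxyprop-1-en-1-yl]phenoxy]-1-(3,4,5-trimethoxyphenyl)propan-1-one, (8S,7′E) | COC/C=C/c1ccc(O[C@@H](C)C(=O)c2cc(OC)c(OC)c(OC)c2)c(OC)c1 | target

## Step count and risks

Total steps: 3. Longest linear sequence: 3 (1 → 3 → 5 → 8).

Steps most likely to fail, in order of risk:

**Step 3** is a new asymmetric hydroacylation. It may fail through no turnover on the aryl vinyl ether, reaction at the wrong alkene, low ee, or epimerisation of C8 by the carbene or base. The fallback sets out from 1 and comes back to the route at 8, taking the stereocentre from the chiral pool. Suzuki coupling of 1 with 4 (Pd(dppf)Cl2, K2CO3, 1,4-dioxane/H2O, 80 °C) gives (E)-2-methoxy-4-(3-methoxyprop-1-en-1-yl)phenol F1. Mitsunobu reaction of F1 with methyl (R)-lactate (PPh3, DIAD, THF, 0 °C to rt) proceeds with clean inversion to methyl (S)-2-[2-methoxy-4-[(E)-3-methoxyprop-1-en-1-yl]phenoxy]propanoate F2. Treatment with MeNH(OMe)·HCl and i-PrMgCl (THF, −20 °C) gives the Weinreb amide (S)-N-methoxy-N-methyl-2-[2-methoxy-4-[(E)-3-methoxyprop-1-en-1-yl]phenoxy]propanamide F3. Addition of commercial 3,4,5-trimethoxyphenylmagnesium bromide (THF, −40 to 0 °C) and a cold NH4Cl quench gives 8 without over-addition.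

**Step 2** may suffer from Heck reaction at the vinyl ether, protodeboronation of 4, or loss of the vinyl ether on silica. The fallback sets out from 3 and comes back at 5, building the side chain stepwise. Heck reaction of 3 with methyl acrylate (Pd(OAc)2, P(o-tol)3, Et3N, DMF, 100 °C) gives methyl (E)-3-[3-methoxy-4-(vinyloxy)phenyl]prop-2-enoate F4. Reduction with i-Bu2AlH (CH2Cl2, −78 °C) gives (E)-3-[3-methoxy-4-(vinyloxy)phenyl]prop-2-en-1-ol F5. O-Methylation (NaH, MeI, THF, 0 °C) gives 5.

**Step 1** may give competing O-acetylation of the hindered guaiacol-type phenol or stall. The fallback sets out from 1 and comes back at 3 by alkylation and elimination. Alkylation of 1 with excess 1,2-dibromoethane (K2CO3, MeCN, reflux) gives 4-bromo-1-(2-bromoethoxy)-2-methoxybenzene F6. E2 elimination with KOt-Bu (THF/DMSO, rt) gives 3.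

## Further compounds

F1 | step 3 | (E)-2-methoxy-4-(3-methoxyprop-1-en-1-yl)phenol | COC/C=C/c1ccc(O)c(OC)c1
F2 | step 3 | methyl (S)-2-[2-methoxy-4-[(E)-3-methoxyprop-1-en-1-yl]phenoxy]propanoate | COC/C=C/c1ccc(O[C@@H](C)C(=O)OC)c(OC)c1
F3 | step 3 | (S)-N-methoxy-N-methyl-2-[2-methoxy-4-[(E)-3-methoxyprop-1-en-1-yl]phenoxy]propanamide | COC/C=C/c1ccc(O[C@@H](C)C(=O)N(C)OC)c(OC)c1
F4 | step 2 | methyl (E)-3-[3-methoxy-4-(vinyloxy)phenyl]prop-2-enoate | COC(=O)/C=C/c1ccc(OC=C)c(OC)c1
F5 | step 2 | (E)-3-[3-methoxy-4-(vinyloxy)phenyl]prop-2-en-1-ol | OC/C=C/c1ccc(OC=C)c(OC)c1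
F6 | step 1 | 4-bromo-1-(2-bromoethoxy)-2-methoxybenzene | BrCCOc1ccc(Br)cc1OC
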